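**Assumption:** Stipulin has no stereocentres and is achiral; the only stereo-element is the (E)-enone C=C, so "single enantiomer" is taken to mean the (E)-isomer as drawn.

## Retrosynthetic overview

1. Disconnect the enone Cα=Cβ bond (Claisen–Schmidt aldol condensation) into an A-ring methyl ketone and a B-ring aldehyde; the E-alkene comes from thermodynamic E1cB dehydration.
2. B-ring aldehyde = 4-hydroxy-3-prenylbenzaldehyde, from ortho C-prenylation of the phenoxide of 4-hydroxybenzaldehyde.
3. A-ring ketone = 2,4-dihydroxy-5-prenylacetophenone, from Friedel–Crafts prenylation of resacetophenone at C-5.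
4. No rings are formed (both arenes are purchased) and no protecting groups are used; the route is convergent, 2 + 1 steps.

Compounds are numbered in order of appearance in the forward route.

## Route

**Step 1**
Reactants: **1** 4-hydroxybenzaldehyde; **2** prenyl bromide (1-bromo-3-methylbut-2-ene)
Product: **3** 4-hydroxy-3-(3-methylbut-2-en-1-yl)benzaldehyde
Conditions: **2** (1.1 equiv), 10% aq. KOH (2 equiv), N2, rt, 24–48 h; wash the basic phase with Et2O to remove the O-prenyl ether, then acidify with cold dilute HCl; SiO2.
Reagents that add atoms: prenyl bromide, CC(C)=CCBr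
Why: Direct ortho C-alkylation of an ambident phenoxide; in water the oxygen is hydrogen-bond solvated, so the soft allylic bromide attacks the ring carbon ortho to O⁻ (both ortho positions are equivalent). Expect roughly 30–45%.

**Step 2**
Reactants: **4** 2,4-dihydroxyacetophenone (resacetophenone); **5** 2-methylbut-3-en-2-ol
Product: **6** 1-[2,4-dihydroxy-5-(3-methylbut-2-en-1-yl)phenyl]ethan-1-one
Conditions: **5** (1.0 equiv), BF3·OEt2 (0.5–1 equiv, slow addition), dry dioxane, rt, 4–12 h, stopped at partial conversion; NaHCO3 quench; SiO2 (recover **4**).
Reagents that add atoms: 2-methylbut-3-en-2-ol, CC(C)(O)C=C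
Why: Friedel–Crafts alkylation by the dimethylallyl cation, which reacts at its primary terminus; the neutral arene is attacked at the less hindered C-5 (ortho to 4-OH, para to 2-OH) in preference to C-3, which is flanked by both OH groups. Expect roughly 20–30%; the 5-isomer shows two aromatic singlets in the ¹H NMR.

**Step 3**
Reactants: **6** 2,4-dihydroxy-5-prenylacetophenone; **3** 4-hydroxy-3-prenylbenzaldehyde
Product: **7** Stipulin, (E)-1-[2,4-dihydroxy-5-(3-methylbut-2-en-1-yl)phenyl]-3-[4-hydroxy-3-(3-methylbut-2-en-1-yl)phenyl]prop-2-en-1-one
Conditions: **3** (1.1 equiv), 50–60% aq. KOH (large excess), EtOH, Ar, 0 °C → rt (warm to 40 °C if slow), 48–72 h; pour onto ice and acidify with cold 1 M HCl to pH 4–5; EtOAc extraction; SiO2 or recrystallisation.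
Reagents that add atoms: none (both fragments are the listed reactants; water is lost)
Why: Claisen–Schmidt condensation of the poly-phenoxide ketone enolate with the aldehyde, followed by E1cB dehydration to the conjugated trans-enone (J ≈ 15–16 Hz). Prenyl groups are inert to base, and the cold, mildly acidic work-up avoids chroman or flavanone formation.

## Compound list

1 | 4-hydroxybenzaldehyde | O=Cc1ccc(O)cc1 | starting material
2 | prenyl bromide | CC(C)=CCBr | starting material
3 | 4-hydroxy-3-(3-methylbut-2-en-1-yl)benzaldehyde | CC(C)=CCc1cc(C=O)ccc1O | intermediate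
4 | 2,4-dihydroxyacetophenone | CC(=O)c1ccc(O)cc1O | starting material
5 | 2-methylbut-3-en-2-ol | CC(C)(O)C=C | starting material
6 | 2,4-dihydroxy-5-(3-methylbut-2-en-1-yl)acetophenone | CC(=O)c1cc(CC=C(C)C)c(O)cc1O | intermediate
7 | Stipulin | CC(C)=CCc1cc(/C=C/C(=O)c2cc(CC=C(C)C)c(O)cc2O)ccc1O | target

## Summary

Total steps: 3.
Longest linear sequence: 2 (step 1 → step 3, or step 2 → step 3).

Steps most likely to fail, with fallbacks:

1. **Step 2 (C-5 versus C-3 prenylation, over-alkylation, chroman formation).** Fallback: install the prenyl group by cross-coupling. Take 5-bromo-2,4-dihydroxyacetophenone (or NBS bromination of **4**), protect as the bis-MOM ether, and run a Stille coupling with tributyl(prenyl)stannane (Pd(PPh3)4, DMF, 90 °C). This fixes the regiochemistry unambiguously, and the MOM ketone then goes into a protected condensation.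

2. **Step 3 (sluggish aldol, because the para-phenoxide deactivates the aldehyde and the ketone is poly-anionic).** Fallback: mask the para-OH groups first (MOMCl/K2CO3 on **3**; selective 4-O-MOM on **6**, whose chelated 2-OH stays free), condense with KOH/EtOH at rt, then remove MOM with dilute HCl/MeOH, brief and monitored. This adds 3 steps.

3. **Step 1 (O- versus C-alkylation, modest yield).** Fallback: a Claisen rearrangement route. O-alkylate **1** with 3-chloro-3-methylbut-1-yne (K2CO3, KI, cat. CuI, acetone), semi-hydrogenate with Lindlar catalyst to the 1,1-dimethylallyl aryl ether, then heat (PhNEt2, about 120–140 °C). The [3,3] shift delivers the linear 3-prenyl phenol **3** exclusively at the ortho position.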